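The route rests on one disconnection. This is the bond between the quaternary oxirane carbon (C2 of the three-membered ring) and the benzene carbon that lies ortho to the oxygen-bearing ring carbon and para to the formyl-bearing one. A metal phenoxide attacking a chelated ketone produces exactly this 1,2,4-relationship. The titanium aryloxide Ti[(R)-BINOLate](OC6H4Br-3)2, with bromine standing in for the formyl group, adds to methyl 3-(tert-butyldiphenylsilyloxy)pyruvate, an acyclic 1,2-dicarbonyl bearing one masked hydroxymethyl arm. One operation forms the aryl–carbon bond and the tertiary carbinol stereocentre with two differentiated one-carbon arms. Reduction, oxirane closure, formylation and a silyl-to-isovaleryl exchange complete the synthesis.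

Key step: step 3

Assumption: (R)-BINOL is taken to direct the aryl carbon to the Re face of the ketone and so to give the (S)-carbinol; if the first run shows the opposite sense, (S)-BINOL is used and nothing else changes.

Remark: no bond to the stereocentre is made or broken after the key step. The ester carbon becomes the oxirane CH2 and the silyloxymethyl arm becomes the acyloxymethyl arm. The (S)-carbinol therefore maps onto the (R)-target, and the descriptor changes on the way come only from the priority rules.

Step 1
Reactants: 1 methyl 2,3-dihydroxypropanoate (racemic)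
Product: 2 methyl 3-[(tert-butyldiphenylsilyl)oxy]-2-hydroxypropanoate (racemic)
Conditions: TBDPSCl (1.05 equiv), imidazole, CH2Cl2, 0 °C
Reagents that add atoms: tert-butyl(chloro)diphenylsilane (TBDPSCl), CC(C)(C)[Si](Cl)(c1ccccc1)c1ccccc1
Why: Silyl ether formation with a bulky chlorosilane selects the unhindered primary hydroxyl over the secondary α-hydroxy ester position, and the racemic carbinol carbon is of no concern because step 2 makes it planar.

Step 2
Reactants: 2 methyl 3-[(tert-butyldiphenylsilyl)oxy]-2-hydroxypropanoate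
Product: 3 methyl 3-[(tert-butyldiphenylsilyl)oxy]-2-oxopropanoate
Conditions: Dess–Martin periodinane, CH2Cl2, 0 °C → rt
Reagents that add atoms: none
Why: Dess–Martin oxidation converts the secondary alcohol into the ketone under mild non-aqueous conditions that leave the silyl ether intact and limit enolisation or hydration of the sensitive α-ketoester, which is used at once.

Step 3
Reactants: 3 methyl 3-[(tert-butyldiphenylsilyl)oxy]-2-oxopropanoate; 4 3-bromophenol
Product: 6 methyl (2S)-2-(4-bromo-2-hydroxyphenyl)-3-[(tert-butyldiphenylsilyl)oxy]-2-hydroxypropanoate, via titanium aryloxide 5 (not isolated)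
Conditions: Ti(OiPr)4 (1.0 equiv), (R)-BINOL (1.0 equiv), 4 (2.0 equiv), toluene, rt, then iPrOH removed azeotropically in vacuo; 3 (1.0 equiv), CH2Cl2, −20 °C → rt; cold aq. NH4Cl, filtration through Celite
Reagents that add atoms: none
Why: Ketoester 3 binds through both carbonyl oxygens to the tetravalent titanium of 5, so an aryloxide ligand and the activated ketone share one metal, and the ortho carbon of that aryloxide attacks the ketone carbon through a six-membered cyclic transition state (Ti–O–C–C···C–O); the ring proton then passes to the second aryloxide, which leaves as 3-bromophenol and restores aromaticity. The closest known reaction type is the ortho-specific Friedel–Crafts hydroxyalkylation of titanium and magnesium phenoxides with pyruvate and glyoxylate esters, practised both with chiral ester auxiliaries and with chiral Lewis acids. No ring is closed; one C–C bond and one stereocentre are made. The stereocentre is controlled by the C2-symmetric BINOLate on the same metal, which should screen the Si face of the chelated ketone so that the aryl carbon arrives on the Re face and gives (S). The step needs ortho-over-para and C6-over-C2 regioselectivity: the tether cannot reach the para carbon, and the ortho carbon between oxygen and bromine is sterically closed, which leaves the carbon para to bromine. Removing every isopropoxide before 3 is added shuts off ester exchange and Meerwein–Ponndorf–Verley reduction of the ketone and gives a more Lewis acidic all-aryloxide titanium, the bulky and weakly basic silyl ether oxygen stays out of the chelate, and a cold near-neutral work-up keeps the new phenol from lactonising onto the ester.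

Step 4
Reactants: 6 methyl (2S)-2-(4-bromo-2-hydroxyphenyl)-3-[(tert-butyldiphenylsilyl)oxy]-2-hydroxypropanoate
Product: 7 methyl (2S)-2-{4-bromo-2-[(triisopropylsilyl)oxy]phenyl}-3-[(tert-butyldiphenylsilyl)oxy]-2-hydroxypropanoate
Conditions: TIPSOTf, 2,6-lutidine, CH2Cl2, −78 → 0 °C
Reagents that add atoms: triisopropylsilyl trifluoromethanesulfonate (TIPSOTf), CC(C)[Si](C(C)C)(C(C)C)OS(=O)(=O)C(F)(F)F
Why: Silylation of the acidic phenol with a silyl triflate and a hindered pyridine base is fast in the cold, the bulk of the triisopropylsilyl group keeps it off the tertiary hydroxyl and makes it slow to migrate later, and early capping stops the phenol from lactonising onto the ester or competing in steps 6 and 7.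

Step 5
Reactants: 7 methyl (2S)-2-{4-bromo-2-[(triisopropylsilyl)oxy]phenyl}-3-[(tert-butyldiphenylsilyl)oxy]-2-hydroxypropanoate
Product: 8 (2R)-2-{4-bromo-2-[(triisopropylsilyl)oxy]phenyl}-3-[(tert-butyldiphenylsilyl)oxy]propane-1,2-diol
Conditions: LiBH4, Et2O–THF, 0 °C → rt; aq. NH4Cl
Reagents that add atoms: none
Why: Chemoselective borohydride reduction of the α-hydroxy ester, helped by the neighbouring hydroxyl, leaves C–Br and both silyl ethers alone, and the weakly basic borate intermediates avoid migration of the silyl group between the two CH2O arms, the one process that would erode the configuration.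

Step 6
Reactants: 8 (2R)-2-{4-bromo-2-[(triisopropylsilyl)oxy]phenyl}-3-[(tert-butyldiphenylsilyl)oxy]propane-1,2-diol
Product: 9 (2S)-2-{4-bromo-2-[(triisopropylsilyl)oxy]phenyl}-3-[(tert-butyldiphenylsilyl)oxy]-2-hydroxypropyl 4-methylbenzenesulfonate
Conditions: TsCl, Et3N, DMAP (cat.), CH2Cl2, 0 °C → rt
Reagents that add atoms: 4-methylbenzenesulfonyl chloride (TsCl), Cc1ccc(cc1)S(=O)(=O)Cl
Why: Sulfonate ester formation discriminates on steric grounds, since the primary hydroxyl reacts while the crowded tertiary benzylic hydroxyl is inert to TsCl, and the amine base forms no alkoxide that could move a silyl group.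

Step 7
Reactants: 9 (2S)-2-{4-bromo-2-[(triisopropylsilyl)oxy]phenyl}-3-[(tert-butyldiphenylsilyl)oxy]-2-hydroxypropyl 4-methylbenzenesulfonate
Product: 10 (2R)-2-{4-bromo-2-[(triisopropylsilyl)oxy]phenyl}-2-{[(tert-butyldiphenylsilyl)oxy]methyl}oxirane
Conditions: NaH, THF, 0 °C
Reagents that add atoms: none
Why: Intramolecular Williamson etherification (3-exo-tet) of the tertiary alkoxide onto the adjacent primary tosylate should outrun migration of either bulky silyl group, uses a non-nucleophilic base that spares the aryl silyl ether, and breaks no bond at the stereocentre, so its spatial arrangement is retained.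

Step 8
Reactants: 10 (2R)-2-{4-bromo-2-[(triisopropylsilyl)oxy]phenyl}-2-{[(tert-butyldiphenylsilyl)oxy]methyl}oxirane
Product: 12 4-[(2R)-2-{[(tert-butyldiphenylsilyl)oxy]methyl}oxiran-2-yl]-3-[(triisopropylsilyl)oxy]benzaldehyde, via aryllithium 11 (not isolated)
Conditions: n-BuLi, THF, −78 °C; DMF, −78 → −20 °C; aq. NH4Cl
Reagents that add atoms: N,N-dimethylformamide (DMF), CN(C)C=O
Why: Bromine–lithium exchange at −78 °C outruns addition of butyllithium to an unactivated oxirane, the lithiated carbon lies para to the oxirane-bearing carbon and cannot reach it, and trapping with DMF (Bouveault aldehyde synthesis) gives the aldehyde without the hot aqueous base of a cross-coupling, while its electron withdrawal para to the benzylic C–O bond steadies the oxirane for the last step.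

Step 9
Reactants: 12 4-[(2R)-2-{[(tert-butyldiphenylsilyl)oxy]methyl}oxiran-2-yl]-3-[(triisopropylsilyl)oxy]benzaldehyde; 13 3-methylbutanoic anhydride (isovaleric anhydride)
Product: 14 {(2R)-2-[4-formyl-2-(3-methylbutanoyloxy)phenyl]oxiran-2-yl}methyl 3-methylbutanoate (CNP0274578.1)
Conditions: Bu4NF (2.5 equiv), 13 (5 equiv), DMAP (cat.), THF, 0 °C → rt
Reagents that add atoms: none
Why: In this fluoride-triggered desilylative acylation, fluoride cleaves the aryl O–Si bond within minutes and the alkyl O–Si bond more slowly, and because 13 (and the acyl fluoride it forms with fluoride) is present from the start each phenoxide or alkoxide is esterified as it appears, so that a free ortho-phenoxide cannot push open the benzylic oxirane, while a Payne shift of the transient epoxy alkoxide is degenerate here and returns the same enantiomer.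

Compound list
1 | methyl 2,3-dihydroxypropanoate (racemic) | COC(=O)C(O)CO | starting material
2 | methyl 3-[(tert-butyldiphenylsilyl)oxy]-2-hydroxypropanoate (racemic) | COC(=O)C(O)CO[Si](c1ccccc1)(c1ccccc1)C(C)(C)C | intermediate
3 | methyl 3-[(tert-butyldiphenylsilyl)oxy]-2-oxopropanoate | COC(=O)C(=O)CO[Si](c1ccccc1)(c1ccccc1)C(C)(C)C | intermediate
4 | 3-bromophenol | Oc1cccc(Br)c1 | starting material
5 | Ti[(R)-BINOLate](OC6H4Br-3)2, formed in the flask (the R axis cannot be written in SMILES) | Brc1cccc(O[Ti]2(Oc3cccc(Br)c3)Oc3ccc4ccccc4c3-c3c(O2)ccc4ccccc34)c1 | intermediate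
6 | methyl (2S)-2-(4-bromo-2-hydroxyphenyl)-3-[(tert-butyldiphenylsilyl)oxy]-2-hydroxypropanoate | CC(C)(C)[Si](c1ccccc1)(c1ccccc1)OC[C@@](O)(c1ccc(Br)cc1O)C(=O)OC | intermediate
7 | methyl (2S)-2-{4-bromo-2-[(triisopropylsilyl)oxy]phenyl}-3-[(tert-butyldiphenylsilyl)oxy]-2-hydroxypropanoate | CC(C)(C)[Si](c1ccccc1)(c1ccccc1)OC[C@@](O)(c1ccc(Br)cc1O[Si](C(C)C)(C(C)C)C(C)C)C(=O)OC | intermediate
8 | (2R)-2-{4-bromo-2-[(triisopropylsilyl)oxy]phenyl}-3-[(tert-butyldiphenylsilyl)oxy]propane-1,2-diol | CC(C)(C)[Si](c1ccccc1)(c1ccccc1)OC[C@@](O)(c1ccc(Br)cc1O[Si](C(C)C)(C(C)C)C(C)C)CO | intermediate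
9 | (2S)-2-{4-bromo-2-[(triisopropylsilyl)oxy]phenyl}-3-[(tert-butyldiphenylsilyl)oxy]-2-hydroxypropyl 4-methylbenzenesulfonate | CC(C)(C)[Si](c1ccccc1)(c1ccccc1)OC[C@@](O)(c1ccc(Br)cc1O[Si](C(C)C)(C(C)C)C(C)C)COS(=O)(=O)c1ccc(C)cc1 | intermediate
10 | (2R)-2-{4-bromo-2-[(triisopropylsilyl)oxy]phenyl}-2-{[(tert-butyldiphenylsilyl)oxy]methyl}oxirane | CC(C)(C)[Si](c1ccccc1)(c1ccccc1)OC[C@@]1(c2ccc(Br)cc2O[Si](C(C)C)(C(C)C)C(C)C)CO1 | intermediate
11 | aryllithium from 10 (Li in place of Br), formed in the flask | CC(C)(C)[Si](c1ccccc1)(c1ccccc1)OC[C@@]1(c2ccc([Li])cc2O[Si](C(C)C)(C(C)C)C(C)C)CO1 | intermediate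
12 | 4-[(2R)-2-{[(tert-butyldiphenylsilyl)oxy]methyl}oxiran-2-yl]-3-[(triisopropylsilyl)oxy]benzaldehyde | CC(C)(C)[Si](c1ccccc1)(c1ccccc1)OC[C@@]1(c2ccc(C=O)cc2O[Si](C(C)C)(C(C)C)C(C)C)CO1 | intermediate
13 | 3-methylbutanoic anhydride | CC(C)CC(=O)OC(=O)CC(C)C | starting material
14 | {(2R)-2-[4-formyl-2-(3-methylbutanoyloxy)phenyl]oxiran-2-yl}methyl 3-methylbutanoate | CC(C)CC(=O)OC[C@@]1(c2ccc(C=O)cc2OC(=O)CC(C)C)CO1 | target

Total step count: 9. Longest linear sequence: 9 steps (1 → 14); 4 enters at step 3 and 13 at step 9.

Steps most likely to fail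

**Step 3.**
- What may go wrong: facial discrimination by the BINOLate may be poor. The bromine-deactivated aryloxide may attack too slowly. The enolisable ketoester may self-condense in the meantime.
- Fallback: auxiliary control in place of a chiral ligand, setting out from 2 and 4 and returning at 8. Transesterification of 2 with (1S,2R,5S)-menthol (Ti(OiPr)4 cat., toluene, reflux) should give menthyl hydroxy ester F1. Dess–Martin oxidation then gives menthyl ketoester F2. Compound 4 and TiCl4 (CH2Cl2, −30 °C) give trichlorotitanium 3-bromophenoxide F3, a stronger Lewis acid. F3 adds to F2 under control of the menthyl group to give menthyl adduct F4. F4 is freed of its epimer by chromatography or crystallisation, and the antipodal menthol is used if the sense is wrong. TIPSOTf and 2,6-lutidine give menthyl silyl ether F5, and LiAlH4 (Et2O, 0 °C) removes the auxiliary reductively to give 8.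

**Step 9.**
- What may go wrong: cleavage of the alkyl O–Si bond may lag because the anhydride ties up fluoride. Long exposure invites opening of the oxirane by carboxylate or by transient phenoxide.
- Fallback: a staged exchange with an acidic fluoride source for the second silyl group, setting out from 12 and returning at 14. Bu4NF (1.0 equiv) with 13 at −40 °C should convert only the aryl silyl ether, giving aryl isovalerate F6. Et3N·3HF (MeCN, rt) then removes the tert-butyldiphenylsilyl group without forming an alkoxide or phenoxide, giving epoxy alcohol F7. Isovaleryl chloride and pyridine (CH2Cl2, 0 °C) give 14.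

**Step 8.**
- What may go wrong: butyllithium or the aryllithium may add to the oxirane, or the aryllithium may be protonated before DMF reaches it.
- Fallback: cross-coupling and oxidative cleavage in place of an organolithium, setting out from 10 and returning at 12. Suzuki–Miyaura coupling with vinylboronic acid pinacol ester (Pd(OAc)2, SPhos, K3PO4, THF–H2O, 40 °C) should give styrene F8. Ozonolysis (O3, CH2Cl2, −78 °C; Me2S) gives 12.

Further compounds
F1 | step 3 | (1S,2R,5S)-2-isopropyl-5-methylcyclohexyl 3-[(tert-butyldiphenylsilyl)oxy]-2-hydroxypropanoate (both C2 epimers) | CC(C)[C@H]1CC[C@H](C)C[C@@H]1OC(=O)C(O)CO[Si](c1ccccc1)(c1ccccc1)C(C)(C)C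
F2 | step 3 | (1S,2R,5S)-2-isopropyl-5-methylcyclohexyl 3-[(tert-butyldiphenylsilyl)oxy]-2-oxopropanoate | CC(C)[C@H]1CC[C@H](C)C[C@@H]1OC(=O)C(=O)CO[Si](c1ccccc1)(c1ccccc1)C(C)(C)C
F3 | step 3 | TiCl3(OC6H4Br-3), trichloro(3-bromophenoxy)titanium | Cl[Ti](Cl)(Cl)Oc1cccc(Br)c1
F4 | step 3 | (1S,2R,5S)-2-isopropyl-5-methylcyclohexyl (2S)-2-(4-bromo-2-hydroxyphenyl)-3-[(tert-butyldiphenylsilyl)oxy]-2-hydroxypropanoate | CC(C)(C)[Si](c1ccccc1)(c1ccccc1)OC[C@@](O)(c1ccc(Br)cc1O)C(=O)O[C@H]1C[C@@H](C)CC[C@@H]1C(C)C
F5 | step 3 | (1S,2R,5S)-2-isopropyl-5-methylcyclohexyl (2S)-2-{4-bromo-2-[(triisopropylsilyl)oxy]phenyl}-3-[(tert-butyldiphenylsilyl)oxy]-2-hydroxypropanoate | CC(C)(C)[Si](c1ccccc1)(c1ccccc1)OC[C@@](O)(c1ccc(Br)cc1O[Si](C(C)C)(C(C)C)C(C)C)C(=O)O[C@H]1C[C@@H](C)CC[C@@H]1C(C)C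
F6 | step 9 | 2-[(2R)-2-{[(tert-butyldiphenylsilyl)oxy]methyl}oxiran-2-yl]-5-formylphenyl 3-methylbutanoate | CC(C)(C)[Si](c1ccccc1)(c1ccccc1)OC[C@@]1(c2ccc(C=O)cc2OC(=O)CC(C)C)CO1
F7 | step 9 | 5-formyl-2-[(2S)-2-(hydroxymethyl)oxiran-2-yl]phenyl 3-methylbutanoate | OC[C@@]1(c2ccc(C=O)cc2OC(=O)CC(C)C)CO1
F8 | step 8 | (2R)-2-{[(tert-butyldiphenylsilyl)oxy]methyl}-2-{4-ethenyl-2-[(triisopropylsilyl)oxy]phenyl}oxirane | CC(C)(C)[Si](c1ccccc1)(c1ccccc1)OC[C@@]1(c2ccc(C=C)cc2O[Si](C(C)C)(C(C)C)C(C)C)CO1
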